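**Retrosynthetic overview**
- The target comes from its quinone by reduction. In that quinone the O–C20 bond of the δ-lactone, the C9–C10 and C8–C14 bonds and the C13–O bond are all cut in one operation, back to a monocyclic ring-A triene ester.
- Enabling feature: on ring A the C19 ester (on C4) and the exocyclic C10=C20 methylene stand 1,3 to each other. Divalent mercury takes the CH2 carbon C20, the chain alkenes close rings B and C at C10, and C19 and C20 end up 1,3-diaxial on the ring-A chair, so the ester oxygen reaches C20 through the six-membered ring O–C20–C10–C5–C4–C19.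
- The triene ester comes from a ring-A sulfone and an allylic bromide (C6–C7 bond by sulfone alkylation, then desulfonylation), followed by unmasking of the quinone.
- The ring-A sulfone comes from a cyclohexenone ester: asymmetric conjugate methylation (C4), formaldehyde aldol locked as a temporary cis γ-lactone (C5), methylenation (C10=C20), thiolate opening. The bromide comes from nerol (its Z alkene later places the C14 substituent axial) and 1,4-dimethoxybenzene.
- Ring order: ring A (bought) → temporary γ-lactone (steps 2–4) → rings B and C and the δ-lactone together (step 13).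

Key step: step 13

Remark: atoms are referred to throughout by the isocopalane numbers of the target (ring A C1–C5, C10; ring B C5–C10; ring C C8, C9, C11–C14; C19 on C4, C20 on C10, C15 the benzylic carbon on C14; α is the face of 5-H, β that of C19 and C20). Methyl 3-oxocyclohex-1-ene-1-carboxylate is assumed to be purchasable.

Step 1
Reactants: 1 methyl 3-oxocyclohex-1-ene-1-carboxylate
Product: 2 methyl (1S)-1-methyl-3-[(trimethylsilyl)oxy]cyclohex-2-ene-1-carboxylate
Conditions: Me2Zn, (CuOTf)2·C6H6 (2.5 mol %), chiral sulfonate-bearing N-heterocyclic carbene ligand (5 mol %), Et2O, −30 °C; then Me3SiOTf, −78 °C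
Reagents that add atoms: dimethylzinc C[Zn]C; trimethylsilyl triflate C[Si](C)(C)OS(=O)(=O)C(F)(F)F
Why: Copper-catalysed asymmetric conjugate addition with enolate trapping, in which methyl should add to the ester-bearing β-carbon of the doubly activated enone under control of the chiral ligand (enantiomer chosen to give S at C4) and the zinc enolate is silylated regiospecifically toward C5.

Step 2
Reactants: 2 methyl (1S)-1-methyl-3-[(trimethylsilyl)oxy]cyclohex-2-ene-1-carboxylate
Product: 4 (3aR,7aS)-7a-methylhexahydro-2-benzofuran-1,4-dione, via hydroxymethyl ketone 3 (not isolated)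
Conditions: aq. HCHO, Yb(OTf)3 (10 mol %), THF, rt; then TsOH·H2O (cat.), toluene, 60 °C
Reagents that add atoms: formaldehyde C=O
Why: Mukaiyama aldol with aqueous formaldehyde followed by acid lactonisation, in which C5 epimerises through the enol of the C10 ketone and only the epimer with CH2OH cis to the ester can close the cis-fused γ-lactone, which should drain the equilibrium and fix C5.

Step 3
Reactants: 4 (3aR,7aS)-7a-methylhexahydro-2-benzofuran-1,4-dione
Product: 5 (3aR,7aS)-7a-methyl-4-methylidenehexahydro-2-benzofuran-1(3H)-one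
Conditions: Zn, CH2Br2, TiCl4, THF/CH2Cl2, 0 °C → rt
Reagents that add atoms: dibromomethane BrCBr
Why: Lombardo methylenation is non-basic, so the hindered C10 ketone should be converted without β-elimination of the acyloxy group or epimerisation at C5, and the lactone carbonyl is left alone.

Step 4
Reactants: 5 (3aR,7aS)-7a-methyl-4-methylidenehexahydro-2-benzofuran-1(3H)-one
Product: 7 methyl (1S,2R)-1-methyl-3-methylidene-2-[(phenylsulfanyl)methyl]cyclohexane-1-carboxylate, via sodium carboxylate 6 (not isolated)
Conditions: PhSNa, DMF, 100 °C; then MeI, rt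
Reagents that add atoms: sodium benzenethiolate [Na+].[S-]c1ccccc1; iodomethane CI
Why: SN2 opening of the γ-lactone at the O–CH2 carbon (alkyl–oxygen cleavage) by thiophenolate and O-methylation of the carboxylate remove the temporary ring without touching C4 or C5.

Step 5
Reactants: 7 methyl (1S,2R)-1-methyl-3-methylidene-2-[(phenylsulfanyl)methyl]cyclohexane-1-carboxylate
Product: 8 methyl (1S,2R)-1-methyl-3-methylidene-2-[(phenylsulfonyl)methyl]cyclohexane-1-carboxylate
Conditions: H2O2 (30 %), (NH4)6Mo7O24·4H2O (5 mol %), EtOH, 0 °C → rt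
Reagents that add atoms: hydrogen peroxide OO
Why: Molybdate-catalysed peroxide oxidation of sulfide to sulfone is chemoselective for sulfur over the 1,1-disubstituted alkene.

Step 6
Reactants: 9 nerol
Product: 10 neryl bromide
Conditions: PBr3, Et2O, −10 °C
Reagents that add atoms: phosphorus tribromide BrP(Br)Br
Why: Conversion of a primary allylic alcohol into the bromide with PBr3 at low temperature should keep the Z alkene.

Step 7
Reactants: 11 1,4-dimethoxybenzene; 10 neryl bromide
Product: 13 2-[(2Z)-3,7-dimethylocta-2,6-dien-1-yl]-1,4-dimethoxybenzene, via aryllithium 12 (not isolated)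
Conditions: n-BuLi, TMEDA, THF, 0 °C; then CuI (10 mol %), 10, −78 → 0 °C
Reagents that add atoms: none
Why: Directed ortho-lithiation followed by copper-catalysed SN2 allylation at the primary carbon of 10 should retain the Z geometry of the future C13=C14 alkene.

Step 8
Reactants: 13 2-[(2Z)-3,7-dimethylocta-2,6-dien-1-yl]-1,4-dimethoxybenzene
Product: 14 (2E,6Z)-8-(2,5-dimethoxyphenyl)-2,6-dimethylocta-2,6-dien-1-ol
Conditions: SeO2 (0.2 equiv), t-BuOOH, salicylic acid (cat.), CH2Cl2, 0 °C → rt
Reagents that add atoms: tert-butyl hydroperoxide CC(C)(C)OO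
Why: Riley allylic oxidation (ene reaction then [2,3]-shift) with catalytic SeO2 should oxidise the (E)-methyl group of the terminal, least hindered trisubstituted alkene and give the E allylic alcohol.

Step 9
Reactants: 14 (2E,6Z)-8-(2,5-dimethoxyphenyl)-2,6-dimethylocta-2,6-dien-1-ol
Product: 15 2-[(2Z,6E)-8-bromo-3,7-dimethylocta-2,6-dien-1-yl]-1,4-dimethoxybenzene
Conditions: PBr3, Et2O, −20 °C
Reagents that add atoms: phosphorus tribromide BrP(Br)Br
Why: Low-temperature bromination of the primary allylic alcohol with PBr3 should proceed without allylic transposition, so both alkene geometries are kept.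

Step 10
Reactants: 8 methyl (1S,2R)-1-methyl-3-methylidene-2-[(phenylsulfonyl)methyl]cyclohexane-1-carboxylate; 15 2-[(2Z,6E)-8-bromo-3,7-dimethylocta-2,6-dien-1-yl]-1,4-dimethoxybenzene
Product: 17 methyl (1S,2R)-2-[(3E,7Z)-9-(2,5-dimethoxyphenyl)-3,7-dimethyl-1-(phenylsulfonyl)nona-3,7-dien-1-yl]-1-methyl-3-methylidenecyclohexane-1-carboxylate (both C6 epimers), via lithiated sulfone 16 (not isolated)
Conditions: LiN(iPr)2, THF/DMPU, −78 °C; then 15, −78 → −20 °C
Reagents that add atoms: none
Why: SN2 alkylation of the α-sulfonyl carbanion with the primary allylic bromide joins C6 to C7, and the new centre at C6 does not matter because the sulfone is removed next.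

Step 11
Reactants: 17 coupled sulfone (both C6 epimers)
Product: 18 methyl (1S,2R)-2-[(3E,7Z)-9-(2,5-dimethoxyphenyl)-3,7-dimethylnona-3,7-dien-1-yl]-1-methyl-3-methylidenecyclohexane-1-carboxylate
Conditions: Na(Hg) (6 % Na), Na2HPO4, MeOH/THF, −20 → 0 °C
Reagents that add atoms: none
Why: Julia-type reductive desulfonylation with sodium amalgam removes the activating group from a non-allylic carbon, so no alkene should change position or geometry.

Step 12
Reactants: 18 dimethoxyarene triene ester
Product: 19 methyl (1S,2R)-2-[(3E,7Z)-9-(3,6-dioxocyclohexa-1,4-dien-1-yl)-3,7-dimethylnona-3,7-dien-1-yl]-1-methyl-3-methylidenecyclohexane-1-carboxylate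
Conditions: (NH4)2Ce(NO3)6, MeCN/H2O, 0 °C
Reagents that add atoms: water O
Why: Oxidative demethylation with ceric ammonium nitrate gives the quinone, which makes the arene non-nucleophilic so that it cannot trap the C13 cation in step 13, while isolated alkenes and the ester are inert.

Step 13
Reactants: 19 quinone triene ester
Product: 23 15-(1,4-benzoquinon-2-yl)-13α-hydroxy-14βH-isocopalan-19,20-olide (5α-H; 9α-H; 8β-CH3; 13β-CH3; CH2-quinone α on C14), via organomercurial 20 (not isolated), via iodide 21 (not isolated), via lactone trifluoroacetate 22 (not isolated)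
Conditions: Hg(O2CCF3)2, MeNO2, −20 °C; then I2, CH2Cl2, 0 °C → rt; then AgOTf, 2,6-lutidine, 0 °C → rt; aq. NaHCO3, THF
Reagents that add atoms: mercury bis(trifluoroacetate) FC(F)(F)C(=O)O[Hg]OC(=O)C(F)(F)F
Why: Mercury-induced cation–olefin bicyclisation, iododemercuration and silver-assisted lactonisation in one flask: divalent mercury, which adds to a 1,1-disubstituted terminal alkene much faster than to trisubstituted ones and can be guided to the β face by the C19 ester carbonyl, takes the CH2 carbon C20, C10 is attacked anti by C9 of the E alkene, the C8 cation by C14 of the Z alkene, and trifluoroacetate caps C13; iodine then replaces mercury at C20, silver triflate ionises the C20–I bond while the C19 ester carbonyl oxygen displaces it, the O-methyl oxocarbenium stage passes its methyl group to 2,6-lutidine, and bicarbonate hydrolyses the tertiary trifluoroacetate. The closest known reaction types are mercury trifluoroacetate polyene cyclisations followed by halodemercuration and the lactonisation of δ-halo esters by carbonyl participation. Ring B closes at C9→C10 and ring C at C14→C8, each 6-endo with respect to the attacking alkene and through a chair, and the δ-lactone closes 6-exo-tet at C20. C10 (C20 axial, β) follows from the trans-decalin chair set by the equatorial C5 side chain, C9 and C8 from anti addition across the E alkene, C14 (CH2-quinone axial, α) from the Z alkene, and C13 (OH equatorial, α) from capture anti to the new C8–C14 bond and away from the axial 8-methyl group. The step needs mercuration at C10=C20 and not at the trisubstituted alkenes, which the steric preference of divalent mercury and ester coordination should secure, and a C13 cation that the arene cannot trap, which the quinone oxidation level secures. Participation of the ester oxygen at the neopentyl C20 must beat a 1,2-alkyl shift, which the 1,3-diaxial placement of C19 and C20 on ring A favours.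

Step 14
Reactants: 23 quinone lactone
Product: 24 15-(2,5-dihydroxyphenyl)-13α-hydroxy-14βH-isocopalan-19,20-olide (the target)
Conditions: Na2S2O4, THF/H2O, rt, N2
Reagents that add atoms: none
Why: Dithionite reduction of the quinone to the hydroquinone is neutral, which avoids acid-induced chromane closure onto the tertiary C13 alcohol and leaves the lactone untouched.

**Compound list**
1 | methyl 3-oxocyclohex-1-ene-1-carboxylate | COC(=O)C1=CC(=O)CCC1 | starting material
2 | methyl (1S)-1-methyl-3-[(trimethylsilyl)oxy]cyclohex-2-ene-1-carboxylate | COC(=O)[C@@]1(C)CCCC(O[Si](C)(C)C)=C1 | intermediate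
3 | methyl (1S)-2-(hydroxymethyl)-1-methyl-3-oxocyclohexane-1-carboxylate (both C2 epimers) | COC(=O)[C@@]1(C)CCCC(=O)C1CO | intermediate
4 | (3aR,7aS)-7a-methylhexahydro-2-benzofuran-1,4-dione | O=C1CCC[C@]2(C)C(=O)OC[C@H]12 | intermediate
5 | (3aR,7aS)-7a-methyl-4-methylidenehexahydro-2-benzofuran-1(3H)-one | C=C1CCC[C@]2(C)C(=O)OC[C@H]12 | intermediate
6 | sodium (1S,2R)-1-methyl-3-methylidene-2-[(phenylsulfanyl)methyl]cyclohexane-1-carboxylate | [Na+].[O-]C(=O)[C@@]1(C)CCCC(=C)[C@H]1CSc1ccccc1 | intermediate
7 | methyl (1S,2R)-1-methyl-3-methylidene-2-[(phenylsulfanyl)methyl]cyclohexane-1-carboxylate | COC(=O)[C@@]1(C)CCCC(=C)[C@H]1CSc1ccccc1 | intermediate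
8 | methyl (1S,2R)-1-methyl-3-methylidene-2-[(phenylsulfonyl)methyl]cyclohexane-1-carboxylate | COC(=O)[C@@]1(C)CCCC(=C)[C@H]1CS(=O)(=O)c1ccccc1 | intermediate
9 | nerol | CC(C)=CCC/C(C)=C\CO | starting material
10 | neryl bromide | CC(C)=CCC/C(C)=C\CBr | intermediate
11 | 1,4-dimethoxybenzene | COc1ccc(OC)cc1 | starting material
12 | (2,5-dimethoxyphenyl)lithium | [Li]c1cc(OC)ccc1OC | intermediate
13 | 2-[(2Z)-3,7-dimethylocta-2,6-dien-1-yl]-1,4-dimethoxybenzene | CC(C)=CCC/C(C)=C\Cc1cc(OC)ccc1OC | intermediate
14 | (2E,6Z)-8-(2,5-dimethoxyphenyl)-2,6-dimethylocta-2,6-dien-1-ol | OC/C(C)=C/CC/C(C)=C\Cc1cc(OC)ccc1OC | intermediate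
15 | 2-[(2Z,6E)-8-bromo-3,7-dimethylocta-2,6-dien-1-yl]-1,4-dimethoxybenzene | BrC/C(C)=C/CC/C(C)=C\Cc1cc(OC)ccc1OC | intermediate
16 | 8 lithiated at the CH2SO2Ph carbon (C6) | COC(=O)[C@@]1(C)CCCC(=C)[C@H]1C([Li])S(=O)(=O)c1ccccc1 | intermediate
17 | methyl (1S,2R)-2-[(3E,7Z)-9-(2,5-dimethoxyphenyl)-3,7-dimethyl-1-(phenylsulfonyl)nona-3,7-dien-1-yl]-1-methyl-3-methylidenecyclohexane-1-carboxylate (both C6 epimers) | COC(=O)[C@@]1(C)CCCC(=C)[C@H]1C(C/C(C)=C/CC/C(C)=C\Cc1cc(OC)ccc1OC)S(=O)(=O)c1ccccc1 | intermediate
18 | methyl (1S,2R)-2-[(3E,7Z)-9-(2,5-dimethoxyphenyl)-3,7-dimethylnona-3,7-dien-1-yl]-1-methyl-3-methylidenecyclohexane-1-carboxylate | COC(=O)[C@@]1(C)CCCC(=C)[C@H]1CC/C(C)=C/CC/C(C)=C\Cc1cc(OC)ccc1OC | intermediate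
19 | methyl (1S,2R)-2-[(3E,7Z)-9-(3,6-dioxocyclohexa-1,4-dien-1-yl)-3,7-dimethylnona-3,7-dien-1-yl]-1-methyl-3-methylidenecyclohexane-1-carboxylate | COC(=O)[C@@]1(C)CCCC(=C)[C@H]1CC/C(C)=C/CC/C(C)=C\CC1=CC(=O)C=CC1=O | intermediate
20 | methyl 15-(1,4-benzoquinon-2-yl)-13α-(trifluoroacetoxy)-20-[(trifluoroacetato)mercurio]-14βH-isocopalan-19-oate | C[C@@]12CC[C@@H]3[C@](C[Hg]OC(=O)C(F)(F)F)(CCC[C@]3(C)C(=O)OC)[C@H]1CC[C@](C)(OC(=O)C(F)(F)F)[C@@H]2CC1=CC(=O)C=CC1=O | intermediate
21 | methyl 15-(1,4-benzoquinon-2-yl)-20-iodo-13α-(trifluoroacetoxy)-14βH-isocopalan-19-oate | C[C@@]12CC[C@@H]3[C@](CI)(CCC[C@]3(C)C(=O)OC)[C@H]1CC[C@](C)(OC(=O)C(F)(F)F)[C@@H]2CC1=CC(=O)C=CC1=O | intermediate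
22 | 15-(1,4-benzoquinon-2-yl)-13α-(trifluoroacetoxy)-14βH-isocopalan-19,20-olide | C[C@@]12CC[C@@H]3[C@]4(CCC[C@]3(C)C(=O)OC4)[C@H]1CC[C@](C)(OC(=O)C(F)(F)F)[C@@H]2CC1=CC(=O)C=CC1=O | intermediate
23 | 15-(1,4-benzoquinon-2-yl)-13α-hydroxy-14βH-isocopalan-19,20-olide | C[C@@]12CC[C@@H]3[C@]4(CCC[C@]3(C)C(=O)OC4)[C@H]1CC[C@](C)(O)[C@@H]2CC1=CC(=O)C=CC1=O | intermediate
24 | 15-(2,5-dihydroxyphenyl)-13α-hydroxy-14βH-isocopalan-19,20-olide | C[C@@]12CC[C@@H]3[C@]4(CCC[C@]3(C)C(=O)OC4)[C@H]1CC[C@](C)(O)[C@@H]2Cc1cc(O)ccc1O | target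

**Step count**
Total: 14 steps. Longest linear sequence: 10 steps (1 → 24 through steps 1–5 and 10–14).

**Steps most likely to fail**

Step 13. When silver ionises the neopentyl C20–I bond, a 1,2-shift of a ring bond to C20 may outrun participation of the ester oxygen, so the cascade would end in ring-expanded material. The fallback sets out from 19. Only the mercury stage is run and quenched with aqueous NaCl/NaHCO3, which should give the chloromercurial methyl 15-(1,4-benzoquinon-2-yl)-20-(chloromercurio)-13α-hydroxy-14βH-isocopalan-19-oate F1. Oxidative demercuration (NaBH4, O2, DMF) is a radical process with no cation at C20 and also reduces the quinone; it should give the hydroquinone triol ester methyl 15-(2,5-dihydroxyphenyl)-13α,20-dihydroxy-14βH-isocopalan-19-oate F2. Neutral transesterification (2-hydroxypyridine cat., toluene, 90 °C) then closes the δ-lactone from the C20 hydroxyl at the C19 carbonyl, which is the other ring bond, with loss of methanol. The sequence returns to the route at 24.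

Step 8. Ene attack of selenium dioxide at the second trisubstituted alkene (C13=C14, not deactivated here) and over-oxidation may erode regioselectivity. The fallback sets out from 13. Terminal-selective bromohydrin formation (NBS, THF/H2O, 0 °C) should give the bromohydrin 3-bromo-8-(2,5-dimethoxyphenyl)-2,6-dimethyloct-6-en-2-ol F3. K2CO3 in MeOH closes it to the epoxide 2-[(2Z)-5-(3,3-dimethyloxiran-2-yl)-3-methylpent-2-en-1-yl]-1,4-dimethoxybenzene F4. Al(OiPr)3 in hot toluene isomerises the epoxide to the isopropenyl carbinol (6Z)-8-(2,5-dimethoxyphenyl)-2,6-dimethylocta-1,6-dien-3-ol F5. PBr3 then converts this by SN2' substitution into the E allylic bromide, and the sequence returns at 15.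

Step 4. SN2 attack at C6, a primary carbon flanked by the branched C5 and the quaternary C4, may be too slow, so that thiolate attack at the carbonyl or drift of the exocyclic alkene takes over. The fallback sets out from 4. Amine-triggered β-elimination of the acyloxy group gives the 2-methylidene ketone carboxylate, and conjugate addition of benzenesulfinate (Et3N cat., PhSO2Na, AcOH, aq. EtOH, 50 °C) should give the keto acid (1S,2S)-1-methyl-3-oxo-2-[(phenylsulfonyl)methyl]cyclohexane-1-carboxylic acid F6. Esterification with Me3SiCHN2 gives its methyl ester F7, and Lombardo methylenation returns to the route at 8. In this variant C5 rests on thermodynamic control only, so its epimer would have to be separated.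

**Further compounds**
F1 | step 13 | methyl 15-(1,4-benzoquinon-2-yl)-20-(chloromercurio)-13α-hydroxy-14βH-isocopalan-19-oate | C[C@@]12CC[C@@H]3[C@](C[Hg]Cl)(CCC[C@]3(C)C(=O)OC)[C@H]1CC[C@](C)(O)[C@@H]2CC1=CC(=O)C=CC1=O
F2 | step 13 | methyl 15-(2,5-dihydroxyphenyl)-13α,20-dihydroxy-14βH-isocopalan-19-oate | C[C@@]12CC[C@@H]3[C@](CO)(CCC[C@]3(C)C(=O)OC)[C@H]1CC[C@](C)(O)[C@@H]2Cc1cc(O)ccc1O
F3 | step 8 | 3-bromo-8-(2,5-dimethoxyphenyl)-2,6-dimethyloct-6-en-2-ol (6Z, racemic at C3) | CC(C)(O)C(Br)CC/C(C)=C\Cc1cc(OC)ccc1OC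
F4 | step 8 | 2-[(2Z)-5-(3,3-dimethyloxiran-2-yl)-3-methylpent-2-en-1-yl]-1,4-dimethoxybenzene (racemic) | CC1(C)OC1CC/C(C)=C\Cc1cc(OC)ccc1OC
F5 | step 8 | (6Z)-8-(2,5-dimethoxyphenyl)-2,6-dimethylocta-1,6-dien-3-ol (racemic) | C=C(C)C(O)CC/C(C)=C\Cc1cc(OC)ccc1OC
F6 | step 4 | (1S,2S)-1-methyl-3-oxo-2-[(phenylsulfonyl)methyl]cyclohexane-1-carboxylic acid | OC(=O)[C@@]1(C)CCCC(=O)[C@H]1CS(=O)(=O)c1ccccc1
F7 | step 4 | methyl (1S,2S)-1-methyl-3-oxo-2-[(phenylsulfonyl)methyl]cyclohexane-1-carboxylate | COC(=O)[C@@]1(C)CCCC(=O)[C@H]1CS(=O)(=O)c1ccccc1
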